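A shortfall of 2.90 % was the number I took from the runs you sent: maple stood at 97.1 % of the substrate charged at 6.00 d, on a plateau carrying a scatter of 0.3 percentage points per reading.

| flask | substrate | coupling partner | remark | time |
|---|---|---|---|---|
| cedar | 0.10 M | 0.15 M | run made earlier |  |
| maple | 0.10 M | 0.57 M | run made earlier |  |
| alpha | 0.10 M | 0.120 M |  | 8.0 d |
| gamma | 0.10 M | 0.300 M |  | 8.0 d |
| theta | 0.10 M | 0.400 M |  | 8.0 d |

| run | time / d | double product / % |
|---|---|---|
| cedar | 0.417 | 4.9 |
| cedar | 0.833 | 12.0 |
| cedar | 1.25 | 18.6 |
| cedar | 2.08 | 28.3 |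
| cedar | 3.00 | 35.8 |
| cedar | 6.00 | 48.5 |
| maple | 0.417 | 37.8 |
| maple | 1.04 | 77.1 |
| maple | 2.08 | 94.2 |
| maple | 3.00 | 96.7 |
| maple | 4.00 | 97.3 |
| maple | 6.00 | 97.1 |

(scatter of a reading: 0.3 percentage points)



- double product at the end, in percent of the substrate charged, for each flask in turn (alpha, gamma, theta)

I followed one substrate molecule. At its fork it could take coupling partner and go on towards double product, or leave by a side exit that I assumed needed a second substrate molecule. With the substrate charge held at 0.10 M, its chance of that exit then went down as [coupling partner] went up. I took the charged partner as a rough stand-in for what the molecule met, and I called the lost share times that charge the loss product, 0.0165 M. My reckoning was: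

lost share = loss product / [coupling partner]

gamma: 0.0165 M / 0.300 M = 5.51 %, so a ceiling of 94.5 %

theta: 0.0165 M / 0.400 M = 4.13 %, so a ceiling of 95.9 %

alpha: 0.0165 M / 0.120 M = 13.8 % lost

The forecast you sent gave 29 % for alpha, 96.5 % for gamma and 97.1 % for theta, reading maple as “about 3% of the charge seems unable to reach double product”. We differed there: my ceilings for gamma and theta stood lower than its values, and for alpha I committed to a lost share, not a yield.

The flasks gave 37.1 % in alpha, 93.6 % in gamma and 96.2 % in theta at 8.0 d.

    2 substrate → homo dimer (k = 0.0610 M⁻¹ h⁻¹)
    coupling partner + single product → double product (k = 0.189 M⁻¹ h⁻¹)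
    substrate + coupling partner → single product (k = 0.425 M⁻¹ h⁻¹)

In alpha, substrate went to single product 4.2 times as fast as to homo dimer at the start, rising to 5.1 times at 0.538 d; homo dimer, each one counted as two, stood at 15.7 % of the substrate charged at 8.00 d, against my 13.8 %. In theta, the second case, homo dimer stood at 3.80 % at 8.00 d, against my 4.13 %.

The data are simulated from invented constants.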